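**Strategy.** The cyclohexenone ring (C1 carbonyl, C2=C3, C4, carbinol C5, C6) is disconnected at C2: without it, C1, C3, C4, C5 and C6 form a cyclopentanone that carries the tertiary carbinol on its β-carbon. This (S)-3-hydroxy-3-nonadecylcyclopentanone comes from asymmetric conjugate borylation–oxidation of 3-nonadecylcyclopent-2-enone. Its kinetic enol silane is cyclopropanated, and the key step, an Ito–Saegusa ring expansion, cuts the bond shared by the three- and five-membered rings of the resulting 1-siloxybicyclo[3.1.0]hexane with FeCl3. One operation thus enlarges the ring by one carbon and, after loss of HCl, places the C2=C3 double bond next to the carbonyl, leaving the C5 stereocentre untouched.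

Key step: step 6

Assumption: (R,R)-QuinoxP* is taken to deliver boron to the Si face of C3 of enone 5; should the sense of induction be the opposite, (S,S)-QuinoxP* is used and nothing else changes.

**Step 1**
Reactants: 1 1-bromononadecane; 2 3-ethoxycyclopent-2-en-1-one
Product: 5 3-nonadecylcyclopent-2-en-1-one, via nonadecylmagnesium bromide 3 (not isolated), via 3-ethoxy-1-nonadecylcyclopent-2-en-1-ol 4 (not isolated)
Conditions: Mg, THF, reflux; then 2, THF, 0 °C → rt; then 1 M HCl, rt
Reagents that add atoms: water, O (the carbonyl oxygen of 5 comes from the aqueous acid)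
Why: Stork–Danheiser alkylative enone transposition, in which the Grignard reagent adds 1,2 to the vinylogous ester and aqueous acid hydrolyses the enol ether and removes the tertiary allylic hydroxyl to give the 3-alkyl enone; no stereocentre is formed.

**Step 2**
Reactants: 5 3-nonadecylcyclopent-2-en-1-one
Product: 7 (S)-3-hydroxy-3-nonadecylcyclopentan-1-one, via (R)-3-nonadecyl-3-(pinacolatoboryl)cyclopentan-1-one 6 (not isolated)
Conditions: B2pin2, Cu(MeCN)4PF6 (cat.), (R,R)-QuinoxP* (cat.), LiOtBu (cat.), THF–DMSO, rt; aqueous work-up; then NaBO3·4H2O, THF–H2O, rt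
Reagents that add atoms: sodium perborate, [Na+].[O-]OB=O
Why: Copper-catalysed asymmetric conjugate borylation of a β-substituted cyclic enone, in which the chiral bisphosphine–Cu–Bpin species delivers boron to the Si face of C3 to give the (R)-boronate, followed by perborate oxidation of the C–B bond with retention (the descriptor changes to S only through the priority rules) under conditions mild enough to spare the β-hydroxy ketone from retro-aldol cleavage and dehydration.

**Step 3**
Reactants: 7 (S)-3-hydroxy-3-nonadecylcyclopentan-1-one
Product: 8 (S)-3-nonadecyl-3-(triethylsilyloxy)cyclopentan-1-one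
Conditions: TESOTf, 2,6-lutidine, CH2Cl2, −78 °C
Reagents that add atoms: triethylsilyl trifluoromethanesulfonate, CC[Si](CC)(CC)OS(=O)(=O)C(F)(F)F
Why: Silyl triflate/hindered-base silylation caps the tertiary alcohol quickly at low temperature without ever forming an alkoxide, so the retro-aldol pathway that could racemise C3 stays closed and the hydroxyl is masked against the LDA of step 4.

**Step 4**
Reactants: 8 (S)-3-nonadecyl-3-(triethylsilyloxy)cyclopentan-1-one
Product: 9 (S)-triethyl{[1-nonadecyl-3-(trimethylsilyloxy)cyclopent-3-en-1-yl]oxy}silane
Conditions: LDA (commercial solution), TMSCl (in situ quench), THF, −78 °C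
Reagents that add atoms: chlorotrimethylsilane, C[Si](C)(C)Cl
Why: Kinetic enolisation with in situ O-silylation should take a proton from the unhindered C5 methylene and not from C2, which is neopentyl-like next to the fully substituted C3 carrying OSiEt3 and the C19 chain, giving the enol silane on the side away from the carbinol; the stereocentre is not involved.

**Step 5**
Reactants: 9 (S)-triethyl{[1-nonadecyl-3-(trimethylsilyloxy)cyclopent-3-en-1-yl]oxy}silane
Product: 10 (3S)-3-nonadecyl-3-(triethylsilyloxy)-1-(trimethylsilyloxy)bicyclo[3.1.0]hexane
Conditions: Et2Zn, CH2I2, CH2Cl2, 0 °C → rt; pyridine quench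
Reagents that add atoms: diiodomethane, ICI
Why: Furukawa-modified Simmons–Smith cyclopropanation, in which the electrophilic zinc carbenoid adds cis to the electron-rich enol ether double bond, the only alkene present; the two faces give two diastereomers that differ only at C1/C5 and converge in step 6.

**Step 6**
Reactants: 10 (3S)-3-nonadecyl-3-(triethylsilyloxy)-1-(trimethylsilyloxy)bicyclo[3.1.0]hexane
Product: 12 (S)-5-nonadecyl-5-(triethylsilyloxy)cyclohex-2-en-1-one, via (5R)-3-chloro-5-nonadecyl-5-(triethylsilyloxy)cyclohexan-1-one 11 (not isolated)
Conditions: FeCl3 (2.5 equiv), DMF, 0 °C → rt; then NaOAc, MeOH, rt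
Reagents that add atoms: none
Why: Ito–Saegusa one-carbon ring expansion: Fe(III) takes the silyl group from the cyclopropyl oxygen (Me3SiCl leaves) and oxidises the iron(III) cyclopropoxide by one electron, the oxy radical undergoes β-scission of the strained zero-bridge C1–C5 bond, and the ring-enlarged secondary 3-oxocyclohexyl radical abstracts chlorine from a second FeCl3 to give β-chloro ketone 11, from which acetate removes HCl (E1cB) to place the double bond at C2=C3. The closest known reaction is the FeCl3/DMF conversion of 1-trimethylsiloxybicyclo[n.1.0]alkanes into 2-cycloalkenones, a reaction type that includes five-to-six-membered cases. No ring is closed: the six-membered ring arises when the bond shared by the three- and five-membered rings is cut, so the cyclopropane methylene becomes C2 of the cyclohexenone. No stereocentre is formed that survives (the C3–Cl centre is lost on elimination), and the C5 carbinol centre, two bonds away from every bond that changes, keeps its configuration, so both diastereomers of 10 should give the same enone. The step needs (i) scission of the internal and not an external cyclopropane bond, secured by the greater stability of the secondary ring radical over a primary one and by the larger strain release, (ii) reaction at the cyclopropyl O–SiMe3 and not at the tertiary O–SiEt3, secured by the easily oxidised cyclopropane and the bulkier TES group in aprotic DMF, and (iii) loss of HCl and not of the β′-silyloxy group (which would lead on to a phenol), secured by chloride being the far better leaving group and by a weak base at room temperature.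

**Step 7**
Reactants: 12 (S)-5-nonadecyl-5-(triethylsilyloxy)cyclohex-2-en-1-one
Product: 13 (S)-5-hydroxy-5-nonadecylcyclohex-2-en-1-one
Conditions: HF·pyridine, pyridine, THF, 0 °C
Reagents that add atoms: none
Why: Buffered fluoride-mediated Si–O cleavage removes the tertiary TES ether without forming an alkoxide or a strong acid, so neither retro-aldol racemisation nor dehydration of the β-hydroxy enone to 3-nonadecylphenol is expected.

**Compound list**
1 | 1-bromononadecane | CCCCCCCCCCCCCCCCCCCBr | starting material
2 | 3-ethoxycyclopent-2-en-1-one | CCOC1=CC(=O)CC1 | starting material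
3 | nonadecylmagnesium bromide | CCCCCCCCCCCCCCCCCCC[Mg]Br | intermediate
4 | 3-ethoxy-1-nonadecylcyclopent-2-en-1-ol (racemic; present as its bromomagnesium alkoxide before the acid is added) | CCCCCCCCCCCCCCCCCCCC1(O)C=C(OCC)CC1 | intermediate
5 | 3-nonadecylcyclopent-2-en-1-one | CCCCCCCCCCCCCCCCCCCC1=CC(=O)CC1 | intermediate
6 | (R)-3-nonadecyl-3-(4,4,5,5-tetramethyl-1,3,2-dioxaborolan-2-yl)cyclopentan-1-one | CCCCCCCCCCCCCCCCCCC[C@]1(B2OC(C)(C)C(C)(C)O2)CCC(=O)C1 | intermediate
7 | (S)-3-hydroxy-3-nonadecylcyclopentan-1-one | CCCCCCCCCCCCCCCCCCC[C@]1(O)CCC(=O)C1 | intermediate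
8 | (S)-3-nonadecyl-3-(triethylsilyloxy)cyclopentan-1-one | CCCCCCCCCCCCCCCCCCC[C@]1(O[Si](CC)(CC)CC)CCC(=O)C1 | intermediate
9 | (S)-triethyl{[1-nonadecyl-3-(trimethylsilyloxy)cyclopent-3-en-1-yl]oxy}silane | CCCCCCCCCCCCCCCCCCC[C@]1(O[Si](CC)(CC)CC)CC=C(O[Si](C)(C)C)C1 | intermediate
10 | (3S)-3-nonadecyl-3-(triethylsilyloxy)-1-(trimethylsilyloxy)bicyclo[3.1.0]hexane (two cis-fused diastereomers at C1/C5) | CCCCCCCCCCCCCCCCCCC[C@]1(O[Si](CC)(CC)CC)CC2CC2(O[Si](C)(C)C)C1 | intermediate
11 | (5R)-3-chloro-5-nonadecyl-5-(triethylsilyloxy)cyclohexan-1-one (both epimers at C3) | CCCCCCCCCCCCCCCCCCC[C@]1(O[Si](CC)(CC)CC)CC(Cl)CC(=O)C1 | intermediate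
12 | (S)-5-nonadecyl-5-(triethylsilyloxy)cyclohex-2-en-1-one | CCCCCCCCCCCCCCCCCCC[C@]1(O[Si](CC)(CC)CC)CC=CC(=O)C1 | intermediate
13 | (S)-5-hydroxy-5-nonadecylcyclohex-2-en-1-one | CCCCCCCCCCCCCCCCCCC[C@]1(O)CC=CC(=O)C1 | target

**Step count and risks**
Total step count: 7. Longest linear sequence: 7 steps (1 → 13).

Steps most likely to fail:

1. Step 6. The Lewis-acidic iron(III) may strip the tertiary silyl ether, and the β-oxygen may then be eliminated with aromatisation; an external cyclopropane bond may also be cut instead of the internal one. The fallback sets out from 9 and comes back at 12. Dibromocarbene (CHBr3, KOtBu, pentane, −30 °C) is added to the enol silane to give (3S)-6,6-dibromo-3-nonadecyl-3-(triethylsilyloxy)-1-(trimethylsilyloxy)bicyclo[3.1.0]hexane F1. Its cyclopropyl-to-allyl cation opening on warming, with loss of bromide and then of the silyl group, should give (S)-2-bromo-5-nonadecyl-5-(triethylsilyloxy)cyclohex-2-en-1-one F2. Palladium-catalysed formate hydrodebromination (Pd(OAc)2, PPh3, HCO2Na, DMF, 60 °C) then gives 12. The ring is still enlarged from five to six members, but by a cationic electrocyclic opening instead of a radical scission, and no iron(III) is present.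

2. Step 2. Facial selectivity may be insufficient for an enone with a C19 chain that is poorly soluble in the polar medium, and the β-hydroxy ketone may undergo retro-aldol cleavage or dehydration during the oxidation. The fallback sets out from 5 and comes back at 7. Asymmetric nucleophilic epoxidation under iminium catalysis (aqueous H2O2, 9-amino-9-deoxy-epi-cinchona alkaloid salt, dioxane; pseudoenantiomer chosen for the required sense) gives the 2,3-epoxide (1S,5S)-5-nonadecyl-6-oxabicyclo[3.1.0]hexan-2-one F3. Reductive cleavage of its Cα–O bond with SmI2 (THF–MeOH, −90 °C) gives 7, with the C–O bond at the quaternary carbon left intact.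

3. Step 4. Regiocontrol of the enolisation may be incomplete; deprotonation at C2 would be followed by loss of silanolate and return to enone 5. The fallback sets out from 7 and comes back at 9. LDA (2.2 equiv, THF, −78 °C) converts the unprotected hydroxy ketone into dilithium (S)-4-nonadecylcyclopent-1-ene-1,4-diolate F4. The alkoxide formed first disfavours a second negative charge on the adjacent C2, so the enolate should form toward C5, as is usual for dianions of β-hydroxy ketones. TMSCl (1 equiv) then silylates the enolate oxygen and TESOTf caps the hindered tertiary alkoxide, giving 9. The mixture is kept at −78 °C throughout to suppress retro-aldol opening of the alkoxide.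

**Further compounds**
F1 | step 6 | (3S)-6,6-dibromo-3-nonadecyl-3-(triethylsilyloxy)-1-(trimethylsilyloxy)bicyclo[3.1.0]hexane | CCCCCCCCCCCCCCCCCCC[C@]1(O[Si](CC)(CC)CC)CC2C(Br)(Br)C2(O[Si](C)(C)C)C1
F2 | step 6 | (S)-2-bromo-5-nonadecyl-5-(triethylsilyloxy)cyclohex-2-en-1-one | CCCCCCCCCCCCCCCCCCC[C@]1(O[Si](CC)(CC)CC)CC=C(Br)C(=O)C1
F3 | step 2 | (1S,5S)-5-nonadecyl-6-oxabicyclo[3.1.0]hexan-2-one | CCCCCCCCCCCCCCCCCCC[C@]12CCC(=O)[C@H]1O2
F4 | step 4 | dilithium (S)-4-nonadecylcyclopent-1-ene-1,4-diolate | CCCCCCCCCCCCCCCCCCC[C@]1(O[Li])CC=C(O[Li])C1
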